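**Plan**

1. Target: (3S,6R)-3-hydroxy-8'-apo-ε-caroten-8'-ol. Retrosynthetic cuts: C11=C12 (Wittig, two C15 halves), then C9=C10 and C7=C8 (two Horner–Wadsworth–Emmons steps), and C11'=C12' inside the chain half (C10 dialdehyde + C5 phosphonate).
2. Enabling feature: in the ε-ring the allyl triad C3–C4=C5 lies between O-bearing C3 and C6, and the exocyclic carbon C7 on C6 is cis to O3. A temporary O3–C7 lactone bridge (2-oxabicyclo[2.2.2]octene) is therefore an allyl cation C3–C4–C5 captured across the ring by a C7 carbonyl oxygen.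
3. The carbocycle is made as a cyclopentene that lacks C4. Dibromocarbene adds C4 as a fused cyclopropane, and silver-induced, strain-releasing opening expands five to six while the C6 carboxamide closes the bridge (step 7).
4. Stereochemistry: CBS reduction sets one carbinol centre; a suprafacial [2,3]-Wittig–Still shift transfers it to C6; the tether relays C6 to C3 (cis). All chain alkenes are E from stabilised olefinations.
5. Helpers taken out: Br on C4 by Bu3SnH, the lactone bridge by iBu2AlH reduction and olefination, the amide nitrogen on hydrolysis.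
6. Forward order: cyclopentene → bicyclo[3.1.0]hexane → ε-ring lactone → C13 ketone → C15 aldehyde; the chain C15 phosphonium salt is made separately; Wittig union; ester reduction.

Key step: step 7

Assumption: ketone 1, dialdehyde 23 and phosphonate 24 are treated as purchasable building blocks.

**Route**

Step 1
Reactants: 1 2,4,4-trimethylcyclopent-2-en-1-one
Product: 2 (1S)-2,4,4-trimethylcyclopent-2-en-1-ol
Conditions: (R)-2-methyl-CBS-oxazaborolidine (10 mol %), BH3·SMe2, THF, −20 °C; aqueous work-up
Reagents that add atoms: none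
Why: Corey–Bakshi–Shibata 1,2-reduction; with the α-methylalkenyl arm of the enone as the large group, the (R)-catalyst is expected to deliver hydride to the face that gives the S carbinol.

Step 2
Reactants: 2 (1S)-2,4,4-trimethylcyclopent-2-en-1-ol
Product: 3 tributyl({[(1S)-2,4,4-trimethylcyclopent-2-en-1-yl]oxy}methyl)stannane
Conditions: KH, THF, 0 °C; then Bu3SnCH2I, rt
Reagents that add atoms: tributyl(iodomethyl)stannane, CCCC[Sn](CI)(CCCC)CCCC
Why: Williamson etherification of the potassium alkoxide with a primary iodide; the carbinol centre is not touched.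

Step 3
Reactants: 3 tributyl({[(1S)-2,4,4-trimethylcyclopent-2-en-1-yl]oxy}methyl)stannane
Product: 5 [(1R)-2,5,5-trimethylcyclopent-2-en-1-yl]methanol, via lithiomethyl ether 4 (not isolated)
Conditions: n-BuLi, THF, −78 °C; then H2O
Reagents that add atoms: none
Why: Tin–lithium exchange followed by [2,3]-Wittig–Still rearrangement; the shift is suprafacial within the ring, so the CH2OH carbon (C7) is delivered to the alkene carbon next to CMe2 (future C6) on the face that carried oxygen, and the alkene moves to the C3/C5 positions.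

Step 4
Reactants: 5 [(1R)-2,5,5-trimethylcyclopent-2-en-1-yl]methanol
Product: 7 (1R)-2,5,5-trimethylcyclopent-2-ene-1-carboxylic acid, via aldehyde 6 (not isolated)
Conditions: TEMPO (cat.), PhI(OAc)2, MeCN/H2O, rt
Reagents that add atoms: water, O
Why: Oxoammonium oxidation of a primary alcohol through the aldehyde hydrate to the acid under near-neutral conditions that should leave the α-centre and the β,γ-alkene in place.

Step 5
Reactants: 7 (1R)-2,5,5-trimethylcyclopent-2-ene-1-carboxylic acid
Product: 9 (1R)-N,N,2,5,5-pentamethylcyclopent-2-ene-1-carboxamide, via acid chloride 8 (not isolated)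
Conditions: (COCl)2, DMF (cat.), CH2Cl2, 0 °C; then Me2NH (2 M in THF, excess), −20 °C to rt
Reagents that add atoms: dimethylamine, CNC
Why: Acyl chloride formation and amidation; the small, nucleophilic amine should acylate faster than the hindered α-hydrogen is removed, so the C6 centre is kept.

Step 6
Reactants: 9 (1R)-N,N,2,5,5-pentamethylcyclopent-2-ene-1-carboxamide
Product: 10 (1S,2R,5R)-6,6-dibromo-N,N,1,3,3-pentamethylbicyclo[3.1.0]hexane-2-carboxamide
Conditions: CHBr3, 50% aq NaOH, BnEt3NCl (cat.), CH2Cl2, 0 °C to rt; product kept cold and used crude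
Reagents that add atoms: bromoform, BrC(Br)Br
Why: Phase-transfer dibromocarbene addition to the electron-rich trisubstituted alkene, expected anti to the carboxamide; the tertiary amide is inert to the base, and either cyclopropane face converges in step 7.

Step 7
Reactants: 10 (1S,2R,5R)-6,6-dibromo-N,N,1,3,3-pentamethylbicyclo[3.1.0]hexane-2-carboxamide
Product: 13 (1S,4R)-6-bromo-5,8,8-trimethyl-2-oxabicyclo[2.2.2]oct-5-en-3-one, via bromoallyl cation 11 (not isolated), via bridged iminium ether 12 (not isolated)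
Conditions: AgOSO2CF3 (1.5 equiv), (CF3)2CHOH/CH2Cl2, 0 °C to rt, dark; then H2O/THF, NaOAc–AcOH buffer (pH 5)
Reagents that add atoms: water, O
Why: Silver abstracts the bromide that lies over the five-membered ring while the C3–C5 cyclopropane σ bond opens in a disrotatory two-electron electrocyclic process (Woodward–Hoffmann–DePuy), so the carbene carbon is inserted as C4 and the cyclopentane becomes the 2-bromocyclohex-2-enyl cation 11 (C3–C4–C5). The closest known reaction type is the silver-promoted electrocyclic opening of ring-fused gem-dibromocyclopropanes with capture of the allyl cation by a tethered heteroatom nucleophile. The carbocycle is thus closed by one-carbon ring expansion (five to six), and the lactone bridge by attack of the amide oxygen on the C3 terminus, a six-membered closure exo to the C3–C4 π bond that gives imidate salt 12, hydrolysed at pH 5 with loss of dimethylamine. The only new stereocentre, C3, is set by the tether: the oxygen can reach C3 only on the ring face that carries C7 at C6, so O3 and C7 end cis whichever face the carbene took in step 6. Regioselectivity for C3 over the tertiary C5 terminus follows because capture at C5 would need a four-membered ring, and 1,2-allylic strain with the C5 methyl holds the C6 carboxamide pseudo-axial over the ring. Proton loss to bromodienes is the competing path; it is kept down by the non-basic, non-nucleophilic medium and by using an amide carbonyl, which traps cations well and cannot fragment with loss of CO2 as a carboxylate could.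

Step 8
Reactants: 13 (1S,4R)-6-bromo-5,8,8-trimethyl-2-oxabicyclo[2.2.2]oct-5-en-3-one
Product: 14 (1S,4R)-5,8,8-trimethyl-2-oxabicyclo[2.2.2]oct-5-en-3-one
Conditions: Bu3SnH, AIBN (cat.), toluene, 80 °C
Reagents that add atoms: none
Why: Radical chain hydrodebromination of the vinyl bromide; the allylic lactone C–O bond, which a palladium catalyst would ionise, is inert to the vinyl radical.

Step 9
Reactants: 14 (1S,4R)-5,8,8-trimethyl-2-oxabicyclo[2.2.2]oct-5-en-3-one
Product: 15 (1S,4R)-5,8,8-trimethyl-2-oxabicyclo[2.2.2]oct-5-en-3-ol (both C3 epimers)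
Conditions: iBu2AlH (1.1 equiv), CH2Cl2, −78 °C; aq KNaC4H4O6
Reagents that add atoms: none
Why: Partial reduction of a lactone to the lactol at low temperature; in the bicyclic form the bridgehead C6–H cannot enolise, so the C6 centre is stored safely at the aldehyde oxidation level.

Step 10
Reactants: 15 (1S,4R)-5,8,8-trimethyl-2-oxabicyclo[2.2.2]oct-5-en-3-ol; 16 diethyl (2-oxopropyl)phosphonate
Product: 18 (3E)-4-[(1R,4S)-4-hydroxy-2,6,6-trimethylcyclohex-2-en-1-yl]but-3-en-2-one, via open hydroxy aldehyde 17 (not isolated)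
Conditions: LiCl, iPr2NEt, MeCN, rt
Reagents that add atoms: none
Why: Horner–Wadsworth–Emmons olefination of a lactol under Masamune–Roush conditions; the lactol opens reversibly to 17, the keto-phosphonate gives the E-enone, and the weak amine base should spare C6 and free the C3 hydroxyl.

Step 11
Reactants: 18 (3E)-4-[(1R,4S)-4-hydroxy-2,6,6-trimethylcyclohex-2-en-1-yl]but-3-en-2-one; 19 diethyl (cyanomethyl)phosphonate
Product: 20 (2E,4E)-5-[(1R,4S)-4-hydroxy-2,6,6-trimethylcyclohex-2-en-1-yl]-3-methylpenta-2,4-dienenitrile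
Conditions: NaH, THF, 0 °C to rt
Reagents that add atoms: none
Why: Horner–Wadsworth–Emmons olefination of the methyl ketone, expected to favour the 2E nitrile (the minor 2Z isomer is to be removed by chromatography); the phosphonate anion is too weak a base to disturb the free hydroxyl or C6.

Step 12
Reactants: 20 (2E,4E)-5-[(1R,4S)-4-hydroxy-2,6,6-trimethylcyclohex-2-en-1-yl]-3-methylpenta-2,4-dienenitrile
Product: 22 (2E,4E)-5-[(1R,4S)-4-hydroxy-2,6,6-trimethylcyclohex-2-en-1-yl]-3-methylpenta-2,4-dienal, via aluminium aldimine 21 (not isolated)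
Conditions: iBu2AlH (2.5 equiv), CH2Cl2, −78 °C; wet silica gel
Reagents that add atoms: water, O
Why: Reduction of a conjugated nitrile stops at the N-aluminium aldimine, which is hydrolysed under near-neutral conditions so that the acid-labile allylic C3 hydroxyl is not ionised.

Step 13
Reactants: 23 (2E,4E,6E)-2,7-dimethylocta-2,4,6-trienedial; 24 ethyl (2E)-4-(diethoxyphosphoryl)-2-methylbut-2-enoate
Product: 25 ethyl (2E,4E,6E,8E,10E)-2,6,11-trimethyl-12-oxododeca-2,4,6,8,10-pentaenoate
Conditions: NaH, THF, 0 °C (anion of 24); added slowly to 23 (excess), −30 °C to rt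
Reagents that add atoms: none
Why: Horner–Wadsworth–Emmons mono-olefination of a symmetrical dialdehyde used in excess; the vinylogous phosphonate reacts at the carbon next to phosphorus and forms the new disubstituted alkene E.

Step 14
Reactants: 25 ethyl (2E,4E,6E,8E,10E)-2,6,11-trimethyl-12-oxododeca-2,4,6,8,10-pentaenoate
Product: 26 ethyl (2E,4E,6E,8E,10E)-12-hydroxy-2,6,11-trimethyldodeca-2,4,6,8,10-pentaenoate
Conditions: NaBH4, EtOH/THF, 0 °C
Reagents that add atoms: none
Why: Chemoselective 1,2-reduction of the aldehyde; the conjugated ester is not reduced by borohydride at this temperature.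

Step 15
Reactants: 26 ethyl (2E,4E,6E,8E,10E)-12-hydroxy-2,6,11-trimethyldodeca-2,4,6,8,10-pentaenoate
Product: 27 [(2E,4E,6E,8E,10E)-12-ethoxy-2,7,11-trimethyl-12-oxododeca-2,4,6,8,10-pentaen-1-yl]triphenylphosphonium bromide
Conditions: PPh3·HBr, CH2Cl2, rt, dark
Reagents that add atoms: triphenylphosphine hydrobromide, Br.c1ccc(cc1)P(c1ccccc1)c1ccccc1
Why: Acid-mediated ionisation of the polyenylic alcohol and capture of the delocalised cation by phosphine at the terminal carbon, the standard way to carotenoid Wittig salts; this fragment has no acid-sensitive group.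

Step 16
Reactants: 22 (2E,4E)-5-[(1R,4S)-4-hydroxy-2,6,6-trimethylcyclohex-2-en-1-yl]-3-methylpenta-2,4-dienal; 27 [(2E,4E,6E,8E,10E)-12-ethoxy-2,7,11-trimethyl-12-oxododeca-2,4,6,8,10-pentaen-1-yl]triphenylphosphonium bromide
Product: 29 ethyl (2E,4E,6E,8E,10E,12E,14E,16E)-17-[(1R,4S)-4-hydroxy-2,6,6-trimethylcyclohex-2-en-1-yl]-2,6,11,15-tetramethylheptadeca-2,4,6,8,10,12,14,16-octaenoate, via phosphorus ylide 28 (not isolated)
Conditions: 1,2-epoxybutane, EtOH, 75 °C, dark, argon; then reflux in n-heptane (Z-to-E equilibration)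
Reagents that add atoms: none
Why: Wittig olefination forming C11=C12; the epoxide takes up HBr and releases the ylide without strong base, which tolerates the free hydroxyl and the C6 centre, and any Z isomer at the new disubstituted bond should equilibrate thermally to all-E.

Step 17
Reactants: 29 ethyl (2E,4E,6E,8E,10E,12E,14E,16E)-17-[(1R,4S)-4-hydroxy-2,6,6-trimethylcyclohex-2-en-1-yl]-2,6,11,15-tetramethylheptadeca-2,4,6,8,10,12,14,16-octaenoate
Product: 30 (2E,4E,6E,8E,10E,12E,14E,16E)-17-[(1R,4S)-4-hydroxy-2,6,6-trimethylcyclohex-2-en-1-yl]-2,6,11,15-tetramethylheptadeca-2,4,6,8,10,12,14,16-octaen-1-ol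
Conditions: iBu2AlH (3.5 equiv), CH2Cl2, −78 to −40 °C; aq KNaC4H4O6; dark, argon
Reagents that add atoms: none
Why: 1,2-Reduction of the conjugated ester to the allylic alcohol with neutral tartrate work-up, which should leave the polyene geometry and the allylic C3 hydroxyl untouched.

**Compound list**

1 | 2,4,4-trimethylcyclopent-2-en-1-one | CC1=CC(C)(C)CC1=O | starting material
2 | (1S)-2,4,4-trimethylcyclopent-2-en-1-ol | O[C@H]1CC(C)(C)C=C1C | intermediate
3 | tributyl({[(1S)-2,4,4-trimethylcyclopent-2-en-1-yl]oxy}methyl)stannane | CCCC[Sn](CCCC)(CCCC)CO[C@H]1CC(C)(C)C=C1C | intermediate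
4 | ({[(1S)-2,4,4-trimethylcyclopent-2-en-1-yl]oxy}methyl)lithium | [Li]CO[C@H]1CC(C)(C)C=C1C | intermediate
5 | [(1R)-2,5,5-trimethylcyclopent-2-en-1-yl]methanol | OC[C@H]1C(C)=CCC1(C)C | intermediate
6 | (1R)-2,5,5-trimethylcyclopent-2-ene-1-carbaldehyde | O=C[C@H]1C(C)=CCC1(C)C | intermediate
7 | (1R)-2,5,5-trimethylcyclopent-2-ene-1-carboxylic acid | OC(=O)[C@H]1C(C)=CCC1(C)C | intermediate
8 | (1R)-2,5,5-trimethylcyclopent-2-ene-1-carbonyl chloride | ClC(=O)[C@H]1C(C)=CCC1(C)C | intermediate
9 | (1R)-N,N,2,5,5-pentamethylcyclopent-2-ene-1-carboxamide | CN(C)C(=O)[C@H]1C(C)=CCC1(C)C | intermediate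
10 | (1S,2R,5R)-6,6-dibromo-N,N,1,3,3-pentamethylbicyclo[3.1.0]hexane-2-carboxamide (CBr2 bridge anti to the carboxamide) | CN(C)C(=O)[C@@H]1C(C)(C)C[C@H]2C(Br)(Br)[C@@]12C | intermediate
11 | (4R)-2-bromo-4-(dimethylcarbamoyl)-3,5,5-trimethylcyclohex-2-en-1-ylium trifluoromethanesulfonate | CN(C)C(=O)[C@@H]1C(C)(C)C[CH+]C(Br)=C1C.[O-]S(=O)(=O)C(F)(F)F | intermediate
12 | (1S,4R)-6-bromo-N,N,5,8,8-pentamethyl-2-oxabicyclo[2.2.2]oct-5-en-3-iminium trifluoromethanesulfonate | C[N+](C)=C1O[C@H]2CC(C)(C)[C@@H]1C(C)=C2Br.[O-]S(=O)(=O)C(F)(F)F | intermediate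
13 | (1S,4R)-6-bromo-5,8,8-trimethyl-2-oxabicyclo[2.2.2]oct-5-en-3-one | O=C1O[C@H]2CC(C)(C)[C@@H]1C(C)=C2Br | intermediate
14 | (1S,4R)-5,8,8-trimethyl-2-oxabicyclo[2.2.2]oct-5-en-3-one | O=C1O[C@H]2CC(C)(C)[C@@H]1C(C)=C2 | intermediate
15 | (1S,4R)-5,8,8-trimethyl-2-oxabicyclo[2.2.2]oct-5-en-3-ol (C3 epimers) | OC1O[C@H]2CC(C)(C)[C@@H]1C(C)=C2 | intermediate
16 | diethyl (2-oxopropyl)phosphonate | CCOP(=O)(CC(C)=O)OCC | starting material
17 | (1R,4S)-4-hydroxy-2,6,6-trimethylcyclohex-2-ene-1-carbaldehyde | O=C[C@H]1C(C)=C[C@@H](O)CC1(C)C | intermediate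
18 | (3E)-4-[(1R,4S)-4-hydroxy-2,6,6-trimethylcyclohex-2-en-1-yl]but-3-en-2-one, (3S,6R)-3-hydroxy-α-ionone | CC(=O)/C=C/[C@H]1C(C)=C[C@@H](O)CC1(C)C | intermediate
19 | diethyl (cyanomethyl)phosphonate | CCOP(=O)(CC#N)OCC | starting material
20 | (2E,4E)-5-[(1R,4S)-4-hydroxy-2,6,6-trimethylcyclohex-2-en-1-yl]-3-methylpenta-2,4-dienenitrile | N#C/C=C(C)/C=C/[C@H]1C(C)=C[C@@H](O)CC1(C)C | intermediate
21 | N-(diisobutylaluminio) aldimine of 22 | CC(C)C[Al](CC(C)C)N=C/C=C(C)/C=C/[C@H]1C(C)=C[C@@H](O)CC1(C)C | intermediate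
22 | (2E,4E)-5-[(1R,4S)-4-hydroxy-2,6,6-trimethylcyclohex-2-en-1-yl]-3-methylpenta-2,4-dienal | O=C/C=C(C)/C=C/[C@H]1C(C)=C[C@@H](O)CC1(C)C | intermediate
23 | (2E,4E,6E)-2,7-dimethylocta-2,4,6-trienedial | O=C/C(C)=C/C=C/C=C(C)/C=O | starting material
24 | ethyl (2E)-4-(diethoxyphosphoryl)-2-methylbut-2-enoate | CCOC(=O)/C(C)=C/CP(=O)(OCC)OCC | starting material
25 | ethyl (2E,4E,6E,8E,10E)-2,6,11-trimethyl-12-oxododeca-2,4,6,8,10-pentaenoate | CCOC(=O)/C(C)=C/C=C/C(C)=C/C=C/C=C(C)/C=O | intermediate
26 | ethyl (2E,4E,6E,8E,10E)-12-hydroxy-2,6,11-trimethyldodeca-2,4,6,8,10-pentaenoate | CCOC(=O)/C(C)=C/C=C/C(C)=C/C=C/C=C(C)/CO | intermediate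
27 | [(2E,4E,6E,8E,10E)-12-ethoxy-2,7,11-trimethyl-12-oxododeca-2,4,6,8,10-pentaen-1-yl]triphenylphosphonium bromide | CCOC(=O)/C(C)=C/C=C/C(C)=C/C=C/C=C(C)/C[P+](c1ccccc1)(c1ccccc1)c1ccccc1.[Br-] | intermediate
28 | ethyl (2E,4E,6E,8E,10E)-2,6,11-trimethyl-12-(triphenyl-λ5-phosphanylidene)dodeca-2,4,6,8,10-pentaenoate | CCOC(=O)/C(C)=C/C=C/C(C)=C/C=C/C=C(C)/C=P(c1ccccc1)(c1ccccc1)c1ccccc1 | intermediate
29 | ethyl (2E,4E,6E,8E,10E,12E,14E,16E)-17-[(1R,4S)-4-hydroxy-2,6,6-trimethylcyclohex-2-en-1-yl]-2,6,11,15-tetramethylheptadeca-2,4,6,8,10,12,14,16-octaenoate | CCOC(=O)/C(C)=C/C=C/C(C)=C/C=C/C=C(C)/C=C/C=C(C)/C=C/[C@H]1C(C)=C[C@@H](O)CC1(C)C | intermediate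
30 | (2E,4E,6E,8E,10E,12E,14E,16E)-17-[(1R,4S)-4-hydroxy-2,6,6-trimethylcyclohex-2-en-1-yl]-2,6,11,15-tetramethylheptadeca-2,4,6,8,10,12,14,16-octaen-1-ol, (3S,6R)-3-hydroxy-8'-apo-ε-caroten-8'-ol | CC1=C[C@@H](O)CC(C)(C)[C@H]1/C=C/C(C)=C/C=C/C(C)=C/C=C/C=C(C)/C=C/C=C(\C)CO | target

**Count and risks**

Total steps: 17. Longest linear sequence: 14 (steps 1–12, 16, 17); steps 13–15 build the chain half.

Steps most likely to fail:

Step 7. Capture of the allyl cation by the amide oxygen may lose to proton loss (diene formation) or to capture by the solvent. The fallback separates ring expansion from the setting of C3. From 10, AgNO3 in aqueous acetone should give, by the same electrocyclic opening with water as external nucleophile, (1R)-3-bromo-4-hydroxy-N,N,2,6,6-pentamethylcyclohex-2-ene-1-carboxamide F1 as a mixture of C4 epimers. Dess–Martin oxidation converges both epimers to (1R)-3-bromo-N,N,2,6,6-pentamethyl-4-oxocyclohex-2-ene-1-carboxamide F2. Luche reduction (NaBH4, CeCl3·7H2O, MeOH, −78 °C), with hydride expected anti to the pseudo-axial carboxamide, should give the cis alcohol (1R,4S)-3-bromo-4-hydroxy-N,N,2,6,6-pentamethylcyclohex-2-ene-1-carboxamide F3. TsOH in toluene at 80 °C should then close the lactone with loss of dimethylamine, returning to the route at 13.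

Step 3. The lithiomethyl ether may be protonated or undergo a [1,2]-shift instead of the [2,3]-shift onto the hindered alkene carbon next to CMe2. The fallback delivers the one-carbon unit by a neutral carbene [2,3]-shift. From 2, heating with N,N-dimethylformamide dimethyl acetal in xylene at 150 °C with removal of methanol should give the mixed acetal 1-methoxy-N,N-dimethyl-1-{[(1S)-2,4,4-trimethylcyclopent-2-en-1-yl]oxy}methanamine F4. This loses methanol to an alkoxy(amino)carbene that rearranges suprafacially to the amide, returning to the route at 9 and replacing steps 2 to 5.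

Step 10. Slow olefination of the hindered bridged lactol may allow base-induced epimerisation at C6 or migration of the ring alkene into conjugation. The fallback makes C7=C8 in two stages, a fast methylenation and an olefin metathesis. From 15, Ph3P=CH2 (from methyltriphenylphosphonium bromide and KN(SiMe3)2, THF, −78 to 0 °C) should give (1S,4R)-4-ethenyl-3,5,5-trimethylcyclohex-2-en-1-ol F5. Cross-metathesis with but-3-en-2-one (second-generation Hoveyda–Grubbs catalyst, RuCl2(H2IMes)(=CH-C6H4-2-OiPr), CH2Cl2, 40 °C) should give the E-enone, returning to the route at 18.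

Further compounds
F1 | step 7 | (1R)-3-bromo-4-hydroxy-N,N,2,6,6-pentamethylcyclohex-2-ene-1-carboxamide (C4 epimers) | CN(C)C(=O)[C@@H]1C(C)(C)CC(O)C(Br)=C1C
F2 | step 7 | (1R)-3-bromo-N,N,2,6,6-pentamethyl-4-oxocyclohex-2-ene-1-carboxamide | CN(C)C(=O)[C@@H]1C(C)(C)CC(=O)C(Br)=C1C
F3 | step 7 | (1R,4S)-3-bromo-4-hydroxy-N,N,2,6,6-pentamethylcyclohex-2-ene-1-carboxamide | CN(C)C(=O)[C@@H]1C(C)(C)C[C@H](O)C(Br)=C1C
F4 | step 3 | 1-methoxy-N,N-dimethyl-1-{[(1S)-2,4,4-trimethylcyclopent-2-en-1-yl]oxy}methanamine | COC(N(C)C)O[C@H]1CC(C)(C)C=C1C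
F5 | step 10 | (1S,4R)-4-ethenyl-3,5,5-trimethylcyclohex-2-en-1-ol | C=C[C@H]1C(C)=C[C@@H](O)CC1(C)C
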